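**Plan**

- Numbering (labdane type, used for all intermediates): decalin C1–C10 with the geminal methyls on C4, ring-fusion CH at C5, acetoxy carbon C6, CH2 at C7, CH(CH3) at C8, carbinol C9, angular-methyl carbon C10; side chain C11, C12; β is the face of the C10 methyl. Cuts: C12–lactam bond (B-alkyl Suzuki coupling), C11=C12 and C9=C11 back to a C9 ketone, C6–O back to a C6 nitro group.
- Enabling feature: ring B carries oxygen on C6 and on C9, para to each other, so C5–C10 and C7–C8 each join a carbon alpha to C6 with a carbon alpha to C9 (like polarity, twice). With C6 written as a nitro carbon, C5–C6–C7 becomes a 2-nitroallyl pivalate (double acceptor) and C8–C9–C10 a ketone (double donor); cutting both bonds opens rings A and B to one acyclic chain.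
- Forward: the chain is assembled from isobutyronitrile, 1,3-dibromopropane, pentan-3-one and 2-nitroethanol; one amine-catalysed cascade closes ring A (C5–C10) and then ring B (C7–C8); C9 methylenation with Nef reaction at C6, reduction, acetylation, dihydroxylation, oxidation, methylenation, side-chain coupling and N-deprotection follow.
- Stereochemistry: C10 (and the trans C5) from the chiral primary amine in the cascade; C8 by equilibration next to the C9 ketone; C6 by hydride delivery to the α face; C9 by α-face dihydroxylation of the exocyclic alkene.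

Key step: step 7

Remark 1: the sense of induction of a cinchona primary amine on a tethered, tetrasubstituted enamine of this kind cannot be assigned from a model with confidence; the quinidine-derived amine is written, and its quinine-derived pseudoenantiomer is the catalyst if the first run shows the mirror-image series.
Remark 2: the bicyclic nitro ketone of the key step is drawn as its equatorial (6α) nitro epimer; the C6 epimer serves equally, because C6 becomes trigonal in the next step.

**Route**

Step 1
Reactants: 1 isobutyronitrile; 2 1,3-dibromopropane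
Product: 4 5-bromo-2,2-dimethylpentanenitrile, via lithiated isobutyronitrile 3 (not isolated)
Conditions: LiN(i-Pr)2 (1.05 equiv), THF, −78 °C; then transfer into 2 (3 equiv), THF, −78 °C to rt
Reagents that add atoms: none
Why: SN2 alkylation of an α-lithiated nitrile, in which inverse addition to excess dibromide should suppress double alkylation and deliver C1–C5 with the quaternary C4.

Step 2
Reactants: 5 pentan-3-one
Product: 6 pentan-3-one N,N-dimethylhydrazone
Conditions: Me2NNH2 (1.5 equiv), AcOH (cat.), EtOH, reflux
Reagents that add atoms: N,N-dimethylhydrazine CN(C)N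
Why: hydrazone condensation, which gives a ketone derivative that can be mono-alkylated cleanly and that is inert to the hydride of step 4.

Step 3
Reactants: 6 pentan-3-one N,N-dimethylhydrazone; 4 5-bromo-2,2-dimethylpentanenitrile
Product: 8 7-(2,2-dimethylhydrazinylidene)-2,2,6-trimethylnonanenitrile (racemic), via lithium azaenolate 7 (not isolated)
Conditions: LiN(i-Pr)2 (1.05 equiv), THF, 0 °C; then 4, −78 °C to rt
Reagents that add atoms: none
Why: hydrazone azaenolate alkylation with a primary bromide should form the C1–C10 bond without polyalkylation, and the nitrile has no α-hydrogen that could interfere.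

Step 4
Reactants: 8 7-(2,2-dimethylhydrazinylidene)-2,2,6-trimethylnonanenitrile
Product: 10 2,2,6-trimethyl-7-oxononanal (racemic), via N-aluminated aldimine 9 (not isolated)
Conditions: i-Bu2AlH (1.3 equiv), toluene, −78 to 0 °C; then 2 M aq. HCl, pentane/THF, 0 °C to rt (short contact)
Reagents that add atoms: water O
Why: partial reduction of the nitrile stops at the aluminated imine while the hydrazone is untouched, and one two-phase acidic hydrolysis should release both the aldehyde (C5) and the ketone (C9) and hold the hydrazine in the aqueous layer.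

Step 5
Reactants: 10 2,2,6-trimethyl-7-oxononanal; 11 2-nitroethanol
Product: 12 9,11-dihydroxy-4,8,8-trimethyl-10-nitroundecan-3-one (mixture of diastereomers)
Conditions: 11 (2 equiv), 1,1,3,3-tetramethylguanidine (0.2 equiv), THF, 0 °C to rt
Reagents that add atoms: none
Why: Henry reaction, chemoselective for the non-enolisable aldehyde over the ketone, brings in C6 and C7; the three stereocentres of the adduct are all removed later.

Step 6
Reactants: 12 9,11-dihydroxy-4,8,8-trimethyl-10-nitroundecan-3-one
Product: 15 (2E)-4,4,8-trimethyl-2-nitro-9-oxoundec-2-en-1-yl 2,2-dimethylpropanoate, via mono-pivalate 13 (not isolated), via mesylate 14 (not isolated)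
Conditions: t-BuCOCl (1.1 equiv), pyridine (2 equiv), CH2Cl2, −20 to 0 °C; then MeSO2Cl (1.5 equiv), Et3N (3.5 equiv), −40 °C to rt
Reagents that add atoms: pivaloyl chloride CC(C)(C)C(=O)Cl
Why: the primary hydroxyl is acylated selectively, and mesylation of the hindered secondary hydroxyl followed by E1cB elimination through the nitronate should expel mesylate (far better leaving group than pivalate) to give the more substituted (E)-nitroalkene with the chain trans to the nitro group.

Step 7
Reactants: 15 (2E)-4,4,8-trimethyl-2-nitro-9-oxoundec-2-en-1-yl 2,2-dimethylpropanoate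
Product: 17 (2R,4S,4aS,8aS)-2,5,5,8a-tetramethyl-4-nitrooctahydronaphthalen-1(2H)-one (trans-fused; 8α-methyl; 6α-nitro in the numbering above), via monocyclic nitroalkene 16 (not isolated)
Conditions: 9-amino-9-deoxy-epi-quinidine (20 mol %), 2-fluorobenzoic acid (40 mol %), toluene (0.01 M), 40 °C; then 1 M aq. HCl, THF, rt
Reagents that add atoms: none
Why: Proposed new method: the primary amine of the catalyst condenses with the C9 ketone and the imine equilibrates with both secondary enamines, of which only the more substituted C9=C10 enamine can reach the nitroalkene, so C10 adds to C5 (Michael addition, 6-exo-trig, ring A), the nitronate expels pivalate (E1cB) to give the 2-nitroallyl compound 16, and the imine, now enolisable only towards C8, adds through C8 to the new terminal nitroalkene carbon C7 (Michael addition, 6-endo-trig, ring B) before hydrolysis releases 17 and the amine. The closest known reaction type is the [3+3] carbocyclisation of ketone enamines with 2-nitroallylic esters (Michael addition, elimination, Michael addition), known between separate partners for cyclic ketones and with chiral amine catalysts, taken together with the known primary-amine-catalysed nitro-Michael additions of alpha-branched carbonyl compounds; new are the tether, which turns the first addition into a ring closure at the branched carbon of an acyclic ketone, and the fused instead of bridged product. C10 is set by the catalyst, whose protonated quinuclidine holds the nitro group by a hydrogen bond and so delivers C5 to one face of the enamine; C5 follows from a chair-like transition state in which the enamine carbon C9 and the nitroalkene carbon C6 are both pseudo-equatorial and the C10 methyl is pseudo-axial, which gives the trans relation of the C10 methyl and the C5 hydrogen; C8 and C6 are epimerisable (alpha to the ketone and to the nitro group) and should settle to the equatorial methyl and nitro groups. The step needs regioselectivity (C10 before C8), secured because attack of C8 on C5 would require an eight-membered ring; it needs chemoselectivity for cyclisation over intermolecular Michael addition and over capture of the amine by the nitroallyl ester, secured by high dilution, the geminal dimethyl group next to C5 and the carboxylic acid co-catalyst; and it needs the congested first addition to be irreversible, secured by the loss of pivalate.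

Step 8
Reactants: 17 (2R,4S,4aS,8aS)-2,5,5,8a-tetramethyl-4-nitrooctahydronaphthalen-1(2H)-one
Product: 20 (3R,4aS,8aS)-3,4a,8,8-tetramethyl-4-methylideneoctahydronaphthalen-1(2H)-one, via potassium nitronate 18 (not isolated), via methylenated potassium nitronate 19 (not isolated)
Conditions: Ph3PCH3Br (5 equiv), KOt-Bu (5.5 equiv), toluene, 90 °C; cool, MeOH; then aq. TiCl3 (5 equiv), NH4OAc buffer (pH 5–6), THF, 0 °C to rt
Reagents that add atoms: methyltriphenylphosphonium bromide C[P+](c1ccccc1)(c1ccccc1)c1ccccc1.[Br-]; water O
Why: the base turns the acidic nitro group into a nitronate that masks C6 while the Wittig ylide methylenates the hindered C9 ketone (C8 having equilibrated to the equatorial α-methyl, since the β-epimer would place its methyl syn-axial to the C10 methyl), and the same nitronate is then reduced by trivalent titanium and hydrolysed to the C6 ketone (reductive Nef reaction).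

Step 9
Reactants: 20 (3R,4aS,8aS)-3,4a,8,8-tetramethyl-4-methylideneoctahydronaphthalen-1(2H)-one
Product: 21 (1R,3R,4aS,8aS)-3,4a,8,8-tetramethyl-4-methylidenedecahydronaphthalen-1-ol (6β-hydroxy, axial)
Conditions: NaBH4 (2 equiv), MeOH/THF, 0 °C
Reagents that add atoms: none
Why: borohydride reduction in which the β face of C6 is blocked by the two syn-axial methyls (C4β and C10), so hydride should arrive from the α face and give the axial 6β-alcohol.

Step 10
Reactants: 21 (1R,3R,4aS,8aS)-3,4a,8,8-tetramethyl-4-methylidenedecahydronaphthalen-1-ol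
Product: 22 (1R,3R,4aS,8aS)-3,4a,8,8-tetramethyl-4-methylidenedecahydronaphthalen-1-yl acetate
Conditions: Ac2O (5 equiv), DMAP (1 equiv), pyridine, 60 °C
Reagents that add atoms: acetic anhydride CC(=O)OC(C)=O
Why: DMAP-catalysed acylation of the only hydroxyl group, done here so that no free 6β-oxygen is present later, when C9 and C11 become electrophilic or are oxidised.

Step 11
Reactants: 22 (1R,3R,4aS,8aS)-3,4a,8,8-tetramethyl-4-methylidenedecahydronaphthalen-1-yl acetate
Product: 23 (1R,3R,4R,4aS,8aS)-4-hydroxy-4-(hydroxymethyl)-3,4a,8,8-tetramethyldecahydronaphthalen-1-yl acetate (9α-hydroxy, 11-hydroxy)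
Conditions: OsO4 (5 mol %), N-methylmorpholine N-oxide (2 equiv), acetone/H2O, rt
Reagents that add atoms: N-methylmorpholine N-oxide C[N+]1([O-])CCOCC1; water O
Why: catalytic syn-dihydroxylation, in which the β face of the exocyclic alkene is shielded by the adjacent axial C10 methyl, so the osmate should form on the α face and place the C9 oxygen α (axial) and C11 β (equatorial).

Step 12
Reactants: 23 (1R,3R,4R,4aS,8aS)-4-hydroxy-4-(hydroxymethyl)-3,4a,8,8-tetramethyldecahydronaphthalen-1-yl acetate
Product: 24 (1R,3R,4R,4aS,8aS)-4-formyl-4-hydroxy-3,4a,8,8-tetramethyldecahydronaphthalen-1-yl acetate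
Conditions: SO3·pyridine (3 equiv), DMSO, Et3N (6 equiv), CH2Cl2, 0 °C
Reagents that add atoms: none
Why: Parikh–Doering oxidation converts the primary alcohol into the aldehyde without cleaving the 1,2-diol and leaves the tertiary alcohol and the acetate alone.

Step 13
Reactants: 24 (1R,3R,4R,4aS,8aS)-4-formyl-4-hydroxy-3,4a,8,8-tetramethyldecahydronaphthalen-1-yl acetate
Product: 25 (1R,3R,4R,4aS,8aS)-4-ethenyl-4-hydroxy-3,4a,8,8-tetramethyldecahydronaphthalen-1-yl acetate
Conditions: Ph3PCH3Br (2.5 equiv), KN(SiMe3)2 (2.4 equiv), THF, 0 °C; then 24, −78 to 0 °C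
Reagents that add atoms: methyltriphenylphosphonium bromide C[P+](c1ccccc1)(c1ccccc1)c1ccccc1.[Br-]
Why: Wittig methylenation of the aldehyde at low temperature adds C12 without touching the hindered axial acetate, and C9 has no hydrogen and cannot epimerise.

Step 14
Reactants: 26 tert-butyl 2,4-dioxopyrrolidine-1-carboxylate
Product: 27 tert-butyl 2-oxo-4-(trifluoromethanesulfonyloxy)-2,5-dihydro-1H-pyrrole-1-carboxylate
Conditions: Tf2O (1.1 equiv), i-Pr2NEt (1.2 equiv), CH2Cl2, −78 °C
Reagents that add atoms: trifluoromethanesulfonic anhydride O=S(=O)(OS(=O)(=O)C(F)(F)F)C(F)(F)F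
Why: O-sulfonylation of the enol form of the β-keto amide gives the vinylogous acyl triflate that carries the complete lactam ring.

Step 15
Reactants: 25 (1R,3R,4R,4aS,8aS)-4-ethenyl-4-hydroxy-3,4a,8,8-tetramethyldecahydronaphthalen-1-yl acetate; 27 tert-butyl 2-oxo-4-(trifluoromethanesulfonyloxy)-2,5-dihydro-1H-pyrrole-1-carboxylate
Product: 29 N-tert-butoxycarbonyl derivative of the target, via alkylborane 28 (not isolated)
Conditions: 9-borabicyclo[3.3.1]nonane dimer (3 equiv B–H), THF, 0 to 50 °C; then 27 (1.5 equiv), Pd(dppf)Cl2 (10 mol %), AsPh3 (10 mol %), K3PO4 (3 equiv), DMF/H2O, rt to 40 °C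
Reagents that add atoms: none
Why: anti-Markovnikov hydroboration of the vinyl group puts boron on C12, and B-alkyl Suzuki–Miyaura coupling with the electron-poor enol triflate (oxidative addition to zerovalent palladium, transmetalation, reductive elimination) should form the C12–C13 bond while the acetate and the tertiary alcohol are tolerated.

Step 16
Reactants: 29 N-tert-butoxycarbonyl derivative of the target
Product: 30 (1R,3R,4R,4aS,8aS)-4-hydroxy-3,4a,8,8-tetramethyl-4-[2-(5-oxo-2,5-dihydro-1H-pyrrol-3-yl)ethyl]decahydronaphthalen-1-yl acetate (target)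
Conditions: Mg(ClO4)2 (0.2 equiv), MeCN, 50 °C
Reagents that add atoms: none
Why: Lewis-acid-assisted cleavage of the tert-butoxycarbonyl group from the acylated nitrogen, selective for this imide-type carbamate, so the acetate and the tertiary alcohol should survive.

**Compound list**

1 | isobutyronitrile | CC(C)C#N | starting material
2 | 1,3-dibromopropane | BrCCCBr | starting material
3 | lithiated isobutyronitrile | CC(C)=C=N[Li] | intermediate
4 | 5-bromo-2,2-dimethylpentanenitrile | N#CC(C)(C)CCCBr | intermediate
5 | pentan-3-one | CCC(=O)CC | starting material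
6 | pentan-3-one N,N-dimethylhydrazone | CCC(CC)=NN(C)C | intermediate
7 | lithium azaenolate of 6 | CC=C(CC)N([Li])N(C)C | intermediate
8 | 7-(2,2-dimethylhydrazinylidene)-2,2,6-trimethylnonanenitrile (racemic) | CCC(=NN(C)C)C(C)CCCC(C)(C)C#N | intermediate
9 | N-(diisobutylalumanyl) aldimine formed from the nitrile of 8 | CCC(=NN(C)C)C(C)CCCC(C)(C)C=N[Al](CC(C)C)CC(C)C | intermediate
10 | 2,2,6-trimethyl-7-oxononanal (racemic) | CCC(=O)C(C)CCCC(C)(C)C=O | intermediate
11 | 2-nitroethanol | OCC[N+](=O)[O-] | starting material
12 | 9,11-dihydroxy-4,8,8-trimethyl-10-nitroundecan-3-one (mixture of diastereomers) | CCC(=O)C(C)CCCC(C)(C)C(O)C(CO)[N+](=O)[O-] | intermediate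
13 | 3-hydroxy-4,4,8-trimethyl-2-nitro-9-oxoundecyl 2,2-dimethylpropanoate | CCC(=O)C(C)CCCC(C)(C)C(O)C(COC(=O)C(C)(C)C)[N+](=O)[O-] | intermediate
14 | 3-(methanesulfonyloxy)-4,4,8-trimethyl-2-nitro-9-oxoundecyl 2,2-dimethylpropanoate | CCC(=O)C(C)CCCC(C)(C)C(OS(C)(=O)=O)C(COC(=O)C(C)(C)C)[N+](=O)[O-] | intermediate
15 | (2E)-4,4,8-trimethyl-2-nitro-9-oxoundec-2-en-1-yl 2,2-dimethylpropanoate (racemic at C8 of the chain) | CCC(=O)C(C)CCCC(C)(C)/C=C(\COC(=O)C(C)(C)C)[N+](=O)[O-] | intermediate
16 | 1-[(1S,2S)-1,3,3-trimethyl-2-(1-nitroethenyl)cyclohexyl]propan-1-one | CCC(=O)[C@@]1(C)CCCC(C)(C)[C@@H]1C(=C)[N+](=O)[O-] | intermediate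
17 | (2R,4S,4aS,8aS)-2,5,5,8a-tetramethyl-4-nitrooctahydronaphthalen-1(2H)-one | [O-][N+](=O)[C@H]1C[C@@H](C)C(=O)[C@@]2(C)CCCC(C)(C)[C@H]12 | intermediate
18 | potassium nitronate of 17 | [K+].[O-][N+]([O-])=C1C[C@@H](C)C(=O)[C@@]2(C)CCCC(C)(C)[C@H]12 | intermediate
19 | potassium nitronate of the 9-methylidene analogue of 17 | [K+].[O-][N+]([O-])=C1C[C@@H](C)C(=C)[C@@]2(C)CCCC(C)(C)[C@H]12 | intermediate
20 | (3R,4aS,8aS)-3,4a,8,8-tetramethyl-4-methylideneoctahydronaphthalen-1(2H)-one | O=C1C[C@@H](C)C(=C)[C@@]2(C)CCCC(C)(C)[C@H]12 | intermediate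
21 | (1R,3R,4aS,8aS)-3,4a,8,8-tetramethyl-4-methylidenedecahydronaphthalen-1-ol | O[C@@H]1C[C@@H](C)C(=C)[C@@]2(C)CCCC(C)(C)[C@H]12 | intermediate
22 | (1R,3R,4aS,8aS)-3,4a,8,8-tetramethyl-4-methylidenedecahydronaphthalen-1-yl acetate | CC(=O)O[C@@H]1C[C@@H](C)C(=C)[C@@]2(C)CCCC(C)(C)[C@H]12 | intermediate
23 | (1R,3R,4R,4aS,8aS)-4-hydroxy-4-(hydroxymethyl)-3,4a,8,8-tetramethyldecahydronaphthalen-1-yl acetate | CC(=O)O[C@@H]1C[C@@H](C)[C@](O)(CO)[C@@]2(C)CCCC(C)(C)[C@H]12 | intermediate
24 | (1R,3R,4R,4aS,8aS)-4-formyl-4-hydroxy-3,4a,8,8-tetramethyldecahydronaphthalen-1-yl acetate | CC(=O)O[C@@H]1C[C@@H](C)[C@](O)(C=O)[C@@]2(C)CCCC(C)(C)[C@H]12 | intermediate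
25 | (1R,3R,4R,4aS,8aS)-4-ethenyl-4-hydroxy-3,4a,8,8-tetramethyldecahydronaphthalen-1-yl acetate | CC(=O)O[C@@H]1C[C@@H](C)[C@](O)(C=C)[C@@]2(C)CCCC(C)(C)[C@H]12 | intermediate
26 | tert-butyl 2,4-dioxopyrrolidine-1-carboxylate | CC(C)(C)OC(=O)N1CC(=O)CC1=O | starting material
27 | tert-butyl 2-oxo-4-(trifluoromethanesulfonyloxy)-2,5-dihydro-1H-pyrrole-1-carboxylate | CC(C)(C)OC(=O)N1CC(OS(=O)(=O)C(F)(F)F)=CC1=O | intermediate
28 | B-alkyl-9-borabicyclo[3.3.1]nonane formed from 25 (boron on C12) | CC(=O)O[C@@H]1C[C@@H](C)[C@](O)(CCB2C3CCCC2CCC3)[C@@]2(C)CCCC(C)(C)[C@H]12 | intermediate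
29 | N-tert-butoxycarbonyl derivative of the target | CC(=O)O[C@@H]1C[C@@H](C)[C@](O)(CCC2=CC(=O)N(C(=O)OC(C)(C)C)C2)[C@@]2(C)CCCC(C)(C)[C@H]12 | intermediate
30 | (1R,3R,4R,4aS,8aS)-4-hydroxy-3,4a,8,8-tetramethyl-4-[2-(5-oxo-2,5-dihydro-1H-pyrrol-3-yl)ethyl]decahydronaphthalen-1-yl acetate | CC(=O)O[C@@H]1C[C@@H](C)[C@](O)(CCC2=CC(=O)NC2)[C@@]2(C)CCCC(C)(C)[C@H]12 | target

**Count and risks**

Total steps: 16. Longest linear sequence: 14 steps (steps 1, 3 to 13, 15 and 16; steps 2 and 14 are side branches).

Step 7. What may go wrong: slow condensation of the branched acyclic ketone with the amine, so that the nitroallyl ester is lost to intermolecular addition or to the amine itself, and poor facial selectivity at C10. The fallback uses known reactions with a stoichiometric base and no chiral catalyst, followed by separation of the enantiomers, and sets out from 15. Slow addition of 15 to KOt-Bu (1.0 equiv) in t-BuOH/THF at high dilution lets the equilibrating enolate react through its more substituted form in the conjugate addition–elimination known for ketone enolates and 2-nitroallyl pivalates; this gives 16 together with its mirror image, the (1R,2R) ketone F1. A second equivalent of KOt-Bu closes ring B to the nitronate 18 and its mirror image, the potassium nitronate F2. Protonation with AcOH gives 17 and its mirror image, the nitro ketone F3, which are separated by preparative chromatography on a chiral stationary phase. The route is rejoined at 17.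

Step 8. What may go wrong: decomposition of the nitronate in the hot ylide solution, stalling of the methylenation at the doubly flanked C9 carbonyl, or interference of the phosphorus residues with the titanium reduction. The fallback reverses the order and masks C6 as a silyl enol ether; it sets out from 17. KOH in MeOH gives nitronate 18, and buffered aqueous TiCl3 converts it into the dione F4. LiN(i-Pr)2 at −78 °C removes a proton from the only α-methylene group (C7) to give the lithium enolate F5, which t-BuMe2SiCl traps as the silyl enol ether F6. Wittig methylenation (Ph3PCH3Br, KOt-Bu, toluene, 90 °C) of the remaining C9 ketone gives the methylidene silyl enol ether F7, and Bu4NF releases the C6 ketone, so that the route is rejoined at 20.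

Step 6. What may go wrong: loss of pivalate instead of mesylate in the elimination, which would give the transposed terminal nitroalkene, or retro-Henry cleavage under the amine base. The fallback introduces the hydroxymethyl group after the nitroalkene has been made; it sets out from 10. Henry reaction with nitromethane gives the nitro alcohol F8; dehydration (DCC, CuCl) gives the (E)-nitroalkene F9. Morita–Baylis–Hillman reaction with aqueous formaldehyde (imidazole, anthranilic acid cat.) gives the 2-nitroallylic alcohol F10, and t-BuCOCl/pyridine gives 15, where the route is rejoined.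

**Further compounds**

F1 | step 7 | 1-[(1R,2R)-1,3,3-trimethyl-2-(1-nitroethenyl)cyclohexyl]propan-1-one (mirror image of 16) | CCC(=O)[C@]1(C)CCCC(C)(C)[C@H]1C(=C)[N+](=O)[O-]
F2 | step 7 | potassium nitronate, mirror image of 18 | [K+].[O-][N+]([O-])=C1C[C@H](C)C(=O)[C@]2(C)CCCC(C)(C)[C@@H]12
F3 | step 7 | (2S,4R,4aR,8aR)-2,5,5,8a-tetramethyl-4-nitrooctahydronaphthalen-1(2H)-one (mirror image of 17) | [O-][N+](=O)[C@@H]1C[C@H](C)C(=O)[C@]2(C)CCCC(C)(C)[C@@H]12
F4 | step 8 | (2R,4aS,8aS)-2,5,5,8a-tetramethylhexahydronaphthalene-1,4(2H,4aH)-dione (6,9-dione) | O=C1C[C@@H](C)C(=O)[C@@]2(C)CCCC(C)(C)[C@H]12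
F5 | step 8 | lithium C6 enolate of F4 (C6=C7) | [Li]OC1=C[C@@H](C)C(=O)[C@@]2(C)CCCC(C)(C)[C@H]12
F6 | step 8 | tert-butyldimethylsilyl enol ether of F4 at C6 (C6=C7) | CC(C)(C)[Si](C)(C)OC1=C[C@@H](C)C(=O)[C@@]2(C)CCCC(C)(C)[C@H]12
F7 | step 8 | 9-methylidene tert-butyldimethylsilyl enol ether | CC(C)(C)[Si](C)(C)OC1=C[C@@H](C)C(=C)[C@@]2(C)CCCC(C)(C)[C@H]12
F8 | step 6 | 9-hydroxy-4,8,8-trimethyl-10-nitrodecan-3-one | CCC(=O)C(C)CCCC(C)(C)C(O)C[N+](=O)[O-]
F9 | step 6 | (9E)-4,8,8-trimethyl-10-nitrodec-9-en-3-one | CCC(=O)C(C)CCCC(C)(C)/C=C/[N+](=O)[O-]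
F10 | step 6 | (9E)-11-hydroxy-4,8,8-trimethyl-10-nitroundec-9-en-3-one | CCC(=O)C(C)CCCC(C)(C)/C=C(\CO)[N+](=O)[O-]
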